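(The earlier runs and the new flask are calculated from invented constants.)

A protic impurity that reacts one for one cannot consume more starting material than its own charge. For Thursday's, Friday's and Monday's that share of the charge is 5.00%, and I called it the quench ceiling: impurity charged over starting material charged, the impurity being the limiting reagent of that side reaction.

| flask | starting material | protic impurity | temperature | remark | time |
|---|---|---|---|---|---|
| beta | 0.54 M | 0.038 M | 90 °C | run made earlier |  |
| zeta | 0.54 M | 0.059 M | 112 °C | run made earlier |  |
| delta | 1.1 M | 0.027 M | 90 °C | run made earlier |  |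
| Thursday's | 0.54 M | 0.0270 M | 100 °C |  | 8.0 min |
| Friday's | 0.54 M | 0.0270 M | 120 °C |  | 8.0 min |
| Monday's | 0.54 M | 0.0270 M | 80 °C |  | 8.0 min |

1. the flask that comes out highest in amount of target, in percent of the starting material charged, or "all alike" when all lie within 1.5 percentage points (Thursday's / Friday's / Monday's / all alike)
2. target at the end, in percent of the starting material charged, Thursday's
3. target at the end, in percent of the starting material charged, Friday's
4. target at the end, in percent of the starting material charged, Monday's

| run | time / min | target / % | starting material / % |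
|---|---|---|---|
| beta | 1.33 | 38.2 | 28.9 |
| beta | 4.00 | 34.4 | 12.6 |
| beta | 6.00 | 30.1 | 11.3 |
| beta | 10.0 | 26.6 | 9.2 |
| beta | 15.0 | 25.7 | 9.8 |
| zeta | 0.500 | 31.0 | 16.8 |
| zeta | 1.33 | 22.6 | 10.9 |
| zeta | 2.00 | 19.7 | 9.5 |
| zeta | 3.00 | 15.9 | 7.7 |
| zeta | 6.00 | 13.5 | 7.0 |
| delta | 3.00 | 37.9 | 16.3 |
| delta | 6.00 | 32.2 | 11.8 |
| delta | 10.0 | 30.2 | 11.3 |
| delta | 12.0 | 27.5 | 10.4 |
| delta | 15.0 | 26.3 | 10.3 |

(scatter of a reading: 0.5 percentage points)

I read the last row of each table against its ceiling. Beta, with a ceiling of 7.04%, held 25.7% target and 9.8% starting material, which left 57.5% of the charge unseen even with the ceiling filled. Delta's ceiling was lower at 2.45%, and its unseen share was 60.9%. The missing material therefore sat mostly outside the quench, in forms I could not read.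

Zeta, with a ceiling of 10.9%, ran hotter than beta and left more unseen, 68.6%, with less target.

The new flasks shared one ceiling and one time, so temperature was what separated them. Beta, the colder of those two runs, had ended with more target than zeta, though their impurity and last reading times differed too. On that reading I committed to Monday's, colder than beta, as highest and above beta's 25.7%, and to Friday's, hotter than zeta, as lowest and below zeta's 13.5%, with Thursday's between.

The forecast named Monday's, with 39% there, 22.3% for Thursday's and 11% for Friday's, holding that “hotter conditions disfavour target”.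

The flasks gave 37.9% in Monday's, 21.6% in Thursday's and 11.5% in Friday's, so Monday's came out highest.

    target ⇌ isomer of the product B (K = 0.650, k = 0.0940 min⁻¹, Ea = 107 kJ mol⁻¹, ΔH = −7.00 kJ mol⁻¹)
    starting material ⇌ dormant form (K = 5.60, k = 0.0890 min⁻¹, Ea = 105 kJ mol⁻¹, ΔH = 16.0 kJ mol⁻¹)
    starting material + protic impurity → quenched substrate (k = 2.40 M⁻¹ min⁻¹, Ea = 47.0 kJ mol⁻¹)
    starting material ⇌ target (K = 2.90, k = 0.330 min⁻¹, Ea = 92.0 kJ mol⁻¹, ΔH = −17.0 kJ mol⁻¹)
    isomer of the product A ⇌ starting material (k = 0.0680 min⁻¹, Ea = 105 kJ mol⁻¹)
    target ⇌ isomer of the product A (K = 0.150, k = 0.0260 min⁻¹, Ea = 111 kJ mol⁻¹, ΔH = −27.0 kJ mol⁻¹)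
    (constants at 80 °C)

The ceiling held: Monday's had 4.83% quenched substrate at 8.00 min, below 5.00%, and Friday's had 4.96%, level with it. A flask like Monday's kept at 65 °C had 4.81% under the same ceiling. Dormant form stood at 69.8% in Friday's against 21.5% in Monday's. What temperature does to the step from starting material to dormant form is the largest single effect on the gap between those flasks: Friday's minus Monday's in target is −26 percentage points with it and −2.1 points without it.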